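**Strategy.** Ring A is disconnected at C3–C4 (labdane numbering). Everything else of the decalin is (S)-carvone: its ring is ring B (C5–C10 with C17), its ketone is C9, and its isopropenyl group is C4 with C18 and C19. Two enolate alkylations at C10 add C20 and a (Z)-3-iodoallyl arm (C1–C3). The key step is a palladium-catalysed 6-exo alkenyl-borylation: the C3 alkenyl iodide adds across the isopropenyl alkene, which closes ring A, creates the quaternary C4, leaves C2=C3 for the cis-diol and puts boron (then oxygen) on C19. The feature exploited is thus the C4(C18)(C19) unit next to the C2–C3 diol. The side chain is joined at C11–C12 by alkyl–alkyl Suzuki coupling.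

Key step: step 5

Remark: bicyclic compounds are numbered as labdanes (C1–C10 decalin, C11–C16 side chain, C17 on C8, C18 and C19 on C4, C20 on C10), "C20 face" means the face of the decalin that carries the C10 methyl group and "H-5 face" the opposite one; ethyl (Z)-3-iodoacrylate, (S)-(+)-carvone and (S)-4-methyldihydrofuran-2(3H)-one are taken as commercial.

**Step 1**
Reactants: 1 ethyl (2Z)-3-iodoprop-2-enoate
Product: 2 (2Z)-3-iodoprop-2-en-1-ol
Conditions: (iBu)2AlH (DIBAL-H, 2.2 equiv), CH2Cl2, −78 °C; aqueous Rochelle salt work-up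
Reagents that add atoms: none
Why: Hydride reduction of the unsaturated ester to the allylic alcohol at low temperature leaves the C–I bond and the (Z) geometry untouched.

**Step 2**
Reactants: 2 (2Z)-3-iodoprop-2-en-1-ol
Product: 3 (1Z)-3-bromo-1-iodoprop-1-ene
Conditions: CBr4, PPh3, CH2Cl2, 0 °C
Reagents that add atoms: carbon tetrabromide, BrC(Br)(Br)Br
Why: Appel bromination displaces the oxyphosphonium ion at the primary allylic carbon under neutral conditions, so the (Z)-iodoalkene is not isomerised.

**Step 3**
Reactants: 4 (S)-(+)-carvone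
Product: 6 (5S,6R)-2,6-dimethyl-5-(prop-1-en-2-yl)cyclohex-2-en-1-one (trans-6-methylcarvone), via lithium dienolate 5 (not isolated)
Conditions: LiN(iPr)2 (LDA), THF, −78 °C; then MeI, −78 °C to 0 °C
Reagents that add atoms: iodomethane, CI
Why: Kinetic deprotonation at the α′-CH2 (future C10) gives the cross-conjugated dienolate, which is C-methylated (enolate alkylation) mainly anti to the isopropenyl group; this centre is planarised again in step 4, so its configuration is of no consequence.

**Step 4**
Reactants: 6 trans-6-methylcarvone; 3 (1Z)-3-bromo-1-iodoprop-1-ene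
Product: 8 (5R,6R)-6-[(2Z)-3-iodoprop-2-en-1-yl]-2,6-dimethyl-5-(prop-1-en-2-yl)cyclohex-2-en-1-one, via lithium dienolate 7 (not isolated)
Conditions: LiN(iPr)2 (LDA), THF, −78 °C; then 3, DMPU, −78 °C to 0 °C
Reagents that add atoms: 3 (1Z)-3-bromo-1-iodoprop-1-ene, BrC/C=C\I
Why: Enolate alkylation in which the tetrasubstituted dienolate holds the neighbouring isopropenyl group pseudoaxial to avoid strain with the enolate methyl group, so the allylic bromide should enter from the opposite face and the new quaternary centre (C10) should carry the iodoallyl arm trans and the methyl group (C20) cis to the isopropenyl group.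

**Step 5**
Reactants: 8 the (Z)-iodoallyl isopropenyl enone
Product: 10 (4aR,5R,8aR)-5-(hydroxymethyl)-2,5,8a-trimethyl-4a,5,8,8a-tetrahydronaphthalen-1(4H)-one (19-hydroxy-11,12,13,14,15,16-hexanorlabda-2,7-dien-9-one), via pinacol boronate 9 (not isolated)
Conditions: Pd(PPh3)4 (5 mol %), B2pin2 (2 equiv), KOAc (3 equiv), 1,4-dioxane, 80 °C; then NaBO3·4H2O, THF/H2O, rt (one pot)
Reagents that add atoms: sodium perborate tetrahydrate, [Na+].[O-]OB=O.O.O.O.O (oxygen of the C19 hydroxyl); bis(pinacolato)diboron, CC1(C)OB(OC1(C)C)B1OC(C)(C)C(C)(C)O1 (boron of intermediate 9 only)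
Why: Zerovalent palladium inserts into the C3–I bond with retention of the (Z) geometry, the alkenylpalladium iodide adds syn across the isopropenyl C4=C19 bond in a 6-exo-trig carbopalladation that closes ring A through the C3–C4 bond, and the neopentyl C19–Pd species, which has no β-hydrogen, is intercepted by acetate-assisted transmetalation with B2pin2 and C–B reductive elimination, after which perborate oxidises C–B to C–OH with retention. The closest known reaction type is the domino Heck cyclisation/borylation of halide-tethered 1,1-disubstituted alkenes, including the alkenyl-borylation of (Z)-1-iodo-1,6-dienes. C4 is the only new stereocentre and is controlled by the C5 and C10 centres: the two arms are trans-diequatorial on ring B, so ring A can only close as a trans-fused half-chair, and in that array the C4=C19 bond must eclipse the C3–Pd bond, which places the flat palladated methylene pseudoaxial on the C20 face while the bulkier methyl group (C18) stays pseudoequatorial next to H-5 and avoids an eclipsing contact with the quaternary C10. The step needs 6-exo over 7-endo insertion, ring closure before direct borylation of the alkenyl iodide, and capture of C19–Pd before its 3-exo attack on the new C2=C3 bond; the first is the normal preference for exo closure onto a 1,1-disubstituted alkene, the second rests on intramolecular insertion being faster than transmetalation, and the third is secured by excess B2pin2 and KOAc. The enone alkene does not compete because it is trisubstituted, electron-poor and would have to be attacked at its α-carbon.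

**Step 6**
Reactants: 10 the ring-A-closed dienone alcohol
Product: 11 2,3,19-trihydroxy-11,12,13,14,15,16-hexanorlabd-7-en-9-one (2-OH and 3-OH cis on the H-5 face)
Conditions: OsO4 (5 mol %), N-methylmorpholine N-oxide, acetone/H2O, rt
Reagents that add atoms: osmium tetroxide, O=[Os](=O)(=O)=O (catalytic oxygen carrier); N-methylmorpholine N-oxide, C[N+]1([O-])CCOCC1; water, O
Why: Upjohn dihydroxylation in which OsO4 adds syn to the C2=C3 bond from the face opposite the pseudoaxial C19 hydroxymethyl and the axial C20 methyl, which should set both carbinol centres on the H-5 face, while the electron-poor trisubstituted enone alkene is spared.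

**Step 7**
Reactants: 11 the triol
Product: 12 2,3-O-isopropylidene-2,3,19-trihydroxy-11,12,13,14,15,16-hexanorlabd-7-en-9-one
Conditions: 2,2-dimethoxypropane, pyridinium p-toluenesulfonate (cat.), acetone, rt
Reagents that add atoms: 2,2-dimethoxypropane, COC(C)(C)OC
Why: Acid-catalysed transketalisation forms the five-membered acetonide of the cis-2,3-diol, and the C19 hydroxyl stays free because O-19 is anti (trans-diaxial) to O-3 and cannot be bridged.

**Step 8**
Reactants: 12 the acetonide ketone
Product: 13 2,3-O-isopropylidene-13,14,15,16-tetranor-12-norlabda-7,9(11)-diene-2,3,19-triol (C9 exocyclic methylene, C19 hydroxyl free)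
Conditions: Ph3PCH3Br (4 equiv), KOtBu (3.8 equiv), toluene, 90 °C
Reagents that add atoms: methyltriphenylphosphonium bromide, C[P+](c1ccccc1)(c1ccccc1)c1ccccc1.[Br-]
Why: Wittig methylenation under forcing conditions, as used for hindered 2,6,6-trisubstituted cyclohexenones, converts the C9 carbonyl group into the exocyclic alkene (C11) while the free alcohol is carried as its alkoxide.

**Step 9**
Reactants: 13 the diene alcohol
Product: 14 19-acetoxy diene acetonide
Conditions: Ac2O, pyridine, 4-dimethylaminopyridine (cat.), CH2Cl2, rt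
Reagents that add atoms: acetic anhydride, CC(=O)OC(C)=O
Why: Nucleophile-catalysed acetylation of the only free hydroxyl group (primary, C19).

**Step 10**
Reactants: 15 (S)-4-methyldihydrofuran-2(3H)-one
Product: 16 (S)-4-bromo-3-methylbutanoic acid
Conditions: HBr (33 % in AcOH), 70 °C
Reagents that add atoms: hydrogen bromide, Br
Why: Acidic ring opening of the γ-lactone by bromide at the primary O–CH2 carbon does not touch the stereocentre, which becomes C13.

**Step 11**
Reactants: 16 (S)-4-bromo-3-methylbutanoic acid
Product: 17 tert-butyl (S)-4-bromo-3-methylbutanoate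
Conditions: isobutene, H2SO4 (cat.), CH2Cl2, sealed vessel, rt
Reagents that add atoms: 2-methylpropene, CC(C)=C
Why: Acid-catalysed addition of the carboxylic acid to isobutene gives the tert-butyl ester without base, so neither relactonisation nor cyclopropane formation can occur.

**Step 12**
Reactants: 14 the 19-acetoxy diene acetonide; 17 tert-butyl (S)-4-bromo-3-methylbutanoate
Product: 19 tert-butyl 19-acetoxy-2,3-O-isopropylidene-2,3-dihydroxylabd-7-en-15-oate, via alkylborane 18 (not isolated)
Conditions: 9-BBN (1.5 equiv), THF, rt; then Pd(OAc)2 (5 mol %), PCy3 (10 mol %), K3PO4·H2O, 17, THF, rt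
Reagents that add atoms: 17 tert-butyl (S)-4-bromo-3-methylbutanoate, BrC[C@@H](C)CC(=O)OC(C)(C)C
Why: Hydroboration with 9-BBN attacks only the terminal carbon of the exocyclic alkene and should deliver hydrogen to C9 from the face opposite the axial C20 methyl (H-9 on the H-5 face, C11 equatorial), and the primary alkylborane then undergoes B-alkyl Suzuki–Miyaura coupling with the primary alkyl bromide under Pd/PCy3 conditions that suppress β-hydride elimination, joining C11 to C12 with C13 untouched.

**Step 13**
Reactants: 19 the protected ester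
Product: 20 (2S,3R,4R,5S,9R,10S,13R)-19-acetoxy-2,3-dihydroxylabd-7-en-15-oic acid (target)
Conditions: CF3CO2H/CH2Cl2/H2O, 0 °C to rt
Reagents that add atoms: none
Why: Aqueous trifluoroacetic acid hydrolyses the acetonide and cleaves the tert-butyl ester through the tert-butyl cation in one operation, while the primary acetate is stable to acid and cannot migrate because O-19 is anti to O-3.

**Compound list**
1 | ethyl (2Z)-3-iodoprop-2-enoate | CCOC(=O)/C=C\I | starting material
2 | (2Z)-3-iodoprop-2-en-1-ol | OC/C=C\I | intermediate
3 | (1Z)-3-bromo-1-iodoprop-1-ene | BrC/C=C\I | intermediate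
4 | (S)-(+)-carvone, (5S)-2-methyl-5-(prop-1-en-2-yl)cyclohex-2-en-1-one | CC(=C)[C@H]1CC=C(C)C(=O)C1 | starting material
5 | lithium dienolate of 4 (deprotonated at C6 of carvone) | CC(=C)[C@H]1CC=C(C)C(O[Li])=C1 | intermediate
6 | (5S,6R)-2,6-dimethyl-5-(prop-1-en-2-yl)cyclohex-2-en-1-one | CC(=C)[C@H]1CC=C(C)C(=O)[C@@H]1C | intermediate
7 | lithium dienolate of 6 | CC(=C)[C@H]1CC=C(C)C(O[Li])=C1C | intermediate
8 | (5R,6R)-6-[(2Z)-3-iodoprop-2-en-1-yl]-2,6-dimethyl-5-(prop-1-en-2-yl)cyclohex-2-en-1-one | CC(=C)[C@H]1CC=C(C)C(=O)[C@]1(C)C/C=C\I | intermediate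
9 | 19-(4,4,5,5-tetramethyl-1,3,2-dioxaborolan-2-yl)-11,12,13,14,15,16-hexanorlabda-2,7-dien-9-one (CH2B on the C20 face, trans ring fusion) | CC1(C)OB(C[C@@]2(C)[C@H]3CC=C(C)C(=O)[C@]3(C)CC=C2)OC1(C)C | intermediate
10 | (4aR,5R,8aR)-5-(hydroxymethyl)-2,5,8a-trimethyl-4a,5,8,8a-tetrahydronaphthalen-1(4H)-one | OC[C@@]1(C)[C@H]2CC=C(C)C(=O)[C@]2(C)CC=C1 | intermediate
11 | 2,3,19-trihydroxy-11,12,13,14,15,16-hexanorlabd-7-en-9-one (2-OH and 3-OH on the H-5 face, C19 on the C20 face) | OC[C@@]1(C)[C@H]2CC=C(C)C(=O)[C@]2(C)C[C@H](O)[C@@H]1O | intermediate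
12 | 2,3-acetonide of 11 | OC[C@@]1(C)[C@H]2CC=C(C)C(=O)[C@]2(C)C[C@H](O3)[C@@H]1OC3(C)C | intermediate
13 | 9-methylidene analogue of 12 (C9=C11, C7=C8 diene, free C19 hydroxyl) | OC[C@@]1(C)[C@H]2CC=C(C)C(=C)[C@]2(C)C[C@H](O3)[C@@H]1OC3(C)C | intermediate
14 | 19-acetate of 13 | CC(=O)OC[C@@]1(C)[C@H]2CC=C(C)C(=C)[C@]2(C)C[C@H](O3)[C@@H]1OC3(C)C | intermediate
15 | (S)-4-methyldihydrofuran-2(3H)-one | O=C1C[C@H](C)CO1 | starting material
16 | (S)-4-bromo-3-methylbutanoic acid | BrC[C@@H](C)CC(=O)O | intermediate
17 | tert-butyl (S)-4-bromo-3-methylbutanoate | BrC[C@@H](C)CC(=O)OC(C)(C)C | intermediate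
18 | C11 B-alkyl-9-borabicyclo[3.3.1]nonane from 14 (H-9 on the H-5 face) | CC(=O)OC[C@@]1(C)[C@H]2CC=C(C)[C@@H](CB4C5CCCC4CCC5)[C@]2(C)C[C@H](O3)[C@@H]1OC3(C)C | intermediate
19 | tert-butyl 19-acetoxy-2,3-O-isopropylidene-2,3-dihydroxylabd-7-en-15-oate | CC(=O)OC[C@@]1(C)[C@H]2CC=C(C)[C@@H](CC[C@@H](C)CC(=O)OC(C)(C)C)[C@]2(C)C[C@H](O3)[C@@H]1OC3(C)C | intermediate
20 | (2S,3R,4R,5S,9R,10S,13R)-19-acetoxy-2,3-dihydroxylabd-7-en-15-oic acid | CC(=O)OC[C@@]1(C)[C@H]2CC=C(C)[C@@H](CC[C@@H](C)CC(=O)O)[C@]2(C)C[C@H](O)[C@@H]1O | target

**Step count.** Total: 13 steps. Longest linear sequence: 10 steps (steps 1, 2, 4 to 9, 12 and 13, from ethyl (Z)-3-iodoacrylate); 9 steps from (S)-carvone.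

**Steps most likely to fail**

1. Step 5. The alkene insertion may proceed through the other face of the isopropenyl group (palladated methylene pseudoequatorial), or transmetalation with B2pin2 may overtake ring closure.

2. Step 12. Transmetalation of the hindered, β-branched alkylborane may be slow, so that β-hydride elimination and reduction of the bromide take over. The fallback sets out from 14 and returns at 19. Hydroboration of 14 as before (borane 18) with NaBO3·4H2O work-up should give the C11 alcohol F1. I2, PPh3 and imidazole convert it into the primary iodide F2. The alkylzinc bromide F3, made from 17 and zinc dust (LiCl, THF), is then joined to F2 by Negishi alkyl–alkyl coupling (Pd(OAc)2, tricyclopentylphosphine, N-methylimidazole, THF/NMP, 80 °C) to give 19; the roles of nucleophile and electrophile are exchanged.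

3. Step 8. Enolisation of the hindered enone by the basic ylide may stall conversion and move the ring alkene out of conjugation. The fallback sets out from 12 and returns at 13. Peterson olefination: Me3SiCH2Li with CeCl3 (THF, −78 °C), a small and weakly basic nucleophile, adds to the C9 carbonyl group to give the β-hydroxysilane F4, and KH in THF eliminates silanolate to give 13.

**Further compounds**
F1 | step 12 | C11 alcohol from 14 (19-acetoxy-2,3-O-isopropylidene-12,13,14,15,16-pentanorlabd-7-ene-2,3,11-triol) | CC(=O)OC[C@@]1(C)[C@H]2CC=C(C)[C@@H](CO)[C@]2(C)C[C@H](O3)[C@@H]1OC3(C)C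
F2 | step 12 | C11 iodide from F1 | CC(=O)OC[C@@]1(C)[C@H]2CC=C(C)[C@@H](CI)[C@]2(C)C[C@H](O3)[C@@H]1OC3(C)C
F3 | step 12 | [(S)-4-tert-butoxy-2-methyl-4-oxobutyl]zinc bromide | Br[Zn]C[C@@H](C)CC(=O)OC(C)(C)C
F4 | step 8 | C9 β-hydroxysilane from 12 (9-hydroxy-9-(trimethylsilylmethyl), hydroxyl on the C20 face) | OC[C@@]1(C)[C@H]2CC=C(C)[C@](O)(C[Si](C)(C)C)[C@]2(C)C[C@H](O3)[C@@H]1OC3(C)C
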